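The reading at 2.5 h lies past the last violet point at 20.0 min, so the useful question is where target stops.

| flask | starting material | other conformer | catalyst | temperature | remark | time |
|---|---|---|---|---|---|---|
| green | 0.10 M | 0.25 equiv | 15 mol% | −10 °C | run made earlier |  |
| violet | 0.10 M | 0.38 equiv | 15 mol% | 25 °C | run made earlier |  |
| teal | 0.10 M | 0.50 equiv | 7.5 mol% | −10 °C | run made earlier |  |
| Wednesday's | 0.10 M | 0.500 equiv | 15 mol% | −5 °C |  | 2.5 h |
| Monday's | 0.10 M | 0.500 equiv | 15 mol% | 25 °C |  | 2.5 h |
| Thursday's | 0.10 M | 0.500 equiv | 15 mol% | 55 °C |  | 2.5 h |

| run | time / min | target / % |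
|---|---|---|
| green | 5.00 | 3 |
| green | 15.0 | 5 |
| green | 25.0 | 4 |
| green | 40.0 | 5 |
| green | 50.0 | 8 |
| green | 80.0 | 14 |
| green | 90.0 | 14 |
| violet | 2.50 | 10 |
| violet | 6.00 | 14 |
| violet | 10.0 | 17 |
| violet | 12.0 | 13 |
| violet | 15.0 | 17 |
| violet | 20.0 | 16 |
| teal | 8.00 | 0 |
| teal | 15.0 | 0 |
| teal | 25.0 | 0 |
| teal | 50.0 | 2 |
| teal | 90.0 | 7 |

(standard deviation of a reading: 1.5 percentage points)

- which flask leads in amount of target, in percent of the starting material and other conformer together charged ("all alike" within 1.5 percentage points) (Wednesday's / Monday's / Thursday's / all alike)
- how much target is there at the end, in percent of the starting material and other conformer together charged: Wednesday's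
- how much target is there at the end, in percent of the starting material and other conformer together charged: Monday's
- how much target is there at the end, in percent of the starting material and other conformer together charged: Thursday's

- in a conversion other conformer counts as not yet reacted

The violet readings at 25 °C stop rising: from 10.0 min on they average 15.8%. Reckoned on the starting material charged, that is 21.7%. That share over the rest is 0.278, the target odds: target made per unit of starting material lost elsewhere. Teal, at half of green's loading, reads half of green's target at 90.0 min, but teal also carries more other conformer, so taking the odds as proportional to c catalyst at fixed temperature is an assumption of this reckoning, not a reading.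

Monday's flask matches violet in temperature and c catalyst, so this reckoning keeps violet's odds and spreads them over Monday's larger charge: 14.5%. Green, still climbing at 90.0 min, extended straight to 2.5 h and rebased for Wednesday's charge, gives 19.4% before any credit for the warmer bath, which in this reckoning puts Wednesday's ahead of Monday's. Violet's 25 °C is the hottest run and stands below Thursday's 55 °C, so this reckoning gives Thursday's no number.

The weak link is the flatness of the plateau. The later violet pair stands 1.5 percentage points above the earlier pair, with a scatter of 1.5 points on that difference, so no fall shows up to 20.0 min. Any later loss comes off 14.5%.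

The forecast puts Wednesday's in the lead: 24% (15% to 35%), then Monday's 15.5% (12.5% to 18.5%) and Thursday's 10% (5% to 16%). Of the violet stop it says: “That looks like an equilibrium ceiling, or possibly catalyst death”. Its Monday's figure differs from the 14.5% reckoned here.

The flasks give 20.7% for Wednesday's, 11.5% for Monday's, below the flat-plateau 14.5%, and 12.8% for Thursday's.

    starting material → uncatalysed product (k = 7.06 × 10⁻⁴ /s, Ea = 80.0 kJ/mol)
    starting material ⇌ other conformer (K = 9.22, k = 0.00228 /s, Ea = 90.0 kJ/mol, ΔH = −4.00 kJ/mol)
    catalyst + other conformer → catalyst + isomer of the product A (k = 1.18 /M/s, Ea = 47.0 kJ/mol)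
    starting material + catalyst → catalyst + target (k = 0.103 /M/s, Ea = 67.0 kJ/mol)
    target + catalyst ⇌ isomer of the product B + catalyst, rate k5*[catalyst]*[target] forward; the back reaction follows from the equilibrium constant (K = 1.00, k = 0.0627 /M/s, Ea = 67.0 kJ/mol, ΔH = −63.0 kJ/mol)
    (constants at 25 °C)

Left until 25.0 h, Wednesday's flask holds 2.78% of target against Thursday's 12.8%, so its lead is gone by then. Thursday's 12.8% is a share of 19.1% of the starting material charged and odds of 0.237, below the 0.278 read from violet. The neighbour of Thursday's flask, at 0.17 M of starting material and the same loading, has c catalyst raised by a factor 1.70. Scaled with c catalyst, its odds reckon to 0.402, its share to 28.7%, and its target to 19.1%. That neighbour flask ends with 18.4% of target.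

(The data come from a simulation for substances that don't exist; scatter was added.)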